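**Retrosynthetic overview**
- The target comes from its hepta-O-benzyl derivative by global hydrogenolysis. Both gallates are already in place, so no late differentiation of phenols is needed.
- C2 and C3 are both set in one flask from a flat, aromatic flavylium (1-benzopyrylium) cation. Hydride adds at C4 to give the flav-2-ene, then IpcBH2 adds syn under reagent control and the borane is oxidised.
- Ring C is the only ring formed. It closes by acid condensation of 4-O-galloyl-2,6-dihydroxybenzaldehyde with 3-O-galloyl-4-O-benzylacetophenone. The two ortho-OH groups are equivalent, so either closure gives the 5-OH/7-O-gallate pattern.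
- The aldehyde comes from phloroglucinol by formylation and para-acylation. The ketone comes from 3,4-dihydroxyacetophenone. The galloyl units come from 3,4,5-tris(benzyloxy)benzoic acid.

Assumption: the ethereal IpcBH2 stock solution is made beforehand from the commercial (+)-α-pinene-series IpcBH2·TMEDA complex with BF3·OEt2 and filtered. It is treated as a reagent and not counted as a step.

**Step 1**
Reactants: 1 phloroglucinol
Product: 3 2,4,6-trihydroxybenzaldehyde, via aryl iminium chloride 2 (not isolated)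
Conditions: [Me2N=CHCl]Cl (1.05 equiv), MeCN–EtOAc, 0 °C → rt; then H2O, 50 °C
Reagents that add atoms: (chloromethylene)dimethyliminium chloride, C[N+](C)=CCl.[Cl-]; water, O
Why: Vilsmeier–Haack formylation works here because all three ring C–H positions are equivalent, so only one product is possible, and the iminium group deactivates the ring against a second attack.

**Step 2**
Reactants: 3 2,4,6-trihydroxybenzaldehyde; 4 3,4,5-tris(benzyloxy)benzoic acid
Product: 5 4-formyl-3,5-dihydroxyphenyl 3,4,5-tris(benzyloxy)benzoate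
Conditions: 4 (1.0 equiv, slow addition), DCC, DMAP (10 mol %), THF, −10 °C → rt
Reagents that add atoms: none
Why: Steglich esterification should favour the unhindered OH para to CHO, because the two ortho-OH groups flank the formyl group and share its chelate, and the product keeps two equivalent ortho-OH groups (one 2H aromatic singlet).

**Step 3**
Reactants: 6 3,4-dihydroxyacetophenone
Product: 7 1-[4-(benzyloxy)-3-hydroxyphenyl]ethan-1-one
Conditions: BnCl (1.05 equiv), NaHCO3, NaI (cat.), DMF, 40 °C
Reagents that add atoms: benzyl chloride, ClCc1ccccc1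
Why: In this Williamson ether synthesis the weak base ionises only the more acidic 4-OH (para to the acetyl group), so that position alone is alkylated.

**Step 4**
Reactants: 7 1-[4-(benzyloxy)-3-hydroxyphenyl]ethan-1-one; 4 3,4,5-tris(benzyloxy)benzoic acid
Product: 8 5-acetyl-2-(benzyloxy)phenyl 3,4,5-tris(benzyloxy)benzoate
Conditions: DCC, DMAP (cat.), CH2Cl2, rt
Reagents that add atoms: none
Why: Steglich esterification of the single remaining phenol is unambiguous, and the neighbouring O-benzyl group blocks any later 3'→4' acyl shift.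

**Step 5**
Reactants: 5 4-formyl-3,5-dihydroxyphenyl 3,4,5-tris(benzyloxy)benzoate; 8 5-acetyl-2-(benzyloxy)phenyl 3,4,5-tris(benzyloxy)benzoate
Product: 10 4'-benzyloxy-5-hydroxy-7,3'-bis[3,4,5-tris(benzyloxy)benzoyloxy]flavylium tetrafluoroborate, via (E)-2-hydroxychalcone 9 (not isolated)
Conditions: HBF4·OEt2 (3 equiv), EtOAc–CH2Cl2, 0 °C → rt, 24–48 h; precipitate with Et2O–hexane
Reagents that add atoms: tetrafluoroboric acid (diethyl etherate), [H+].F[B-](F)(F)F
Why: This is a Robinson-type flavylium synthesis (acid-catalysed crossed aldol condensation, then cyclodehydration) in which either equivalent ortho-OH closes ring C to the same isomer (5-OH free, gallate at C7), aryl esters tolerate these anhydrous acid conditions, and BF4− cannot dealkylate the benzyl ethers.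

**Step 6**
Reactants: 10 4'-benzyloxy-5-hydroxy-7,3'-bis[3,4,5-tris(benzyloxy)benzoyloxy]flavylium tetrafluoroborate
Product: 13 (2R,3S)-4'-O-benzyl-7,3'-bis-O-[3,4,5-tris(benzyloxy)benzoyl]catechin, via flav-2-ene 11 (not isolated), via C3-isopinocampheylborane 12 (not isolated)
Conditions: BNAH (1-benzyl-1,4-dihydronicotinamide, 1.0 equiv), CH2Cl2, −40 °C, filter under Ar; IpcBH2 [(+)-α-pinene series, 2.5 equiv, one equiv taken up by the phenol O–H], Et2O–CH2Cl2, −25 °C, 36 h; 30% H2O2, pH 7 phosphate buffer, THF, 0 °C → rt; recrystallise 13 to raise ee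
Reagents that add atoms: hydrogen peroxide, OO (the C3 oxygen); monoisopinocampheylborane, C[C@H]1[C@H](B)C[C@@H]2C[C@H]1C2(C)C (boron and Ipc enter 12 only and are gone in 13)
Why: Proposed new method: this is a one-flask dearomative hydride transfer and asymmetric hydroboration of a flavylium ion, in which the NADH model delivers hydride to the open C4 of the 2-aryl-1-benzopyrylium (C2 is shielded by the aryl group, and the by-product is a non-acidic, insoluble pyridinium salt, so the acid-labile enol ether 11 survives), IpcBH2 then adds H and B syn across C2=C3 with boron at C3 (β to both O1 and the aryl group), which places aryl and boron trans and fixes both stereocentres at once, the face is chosen by the reagent as in the Brown hydroboration of 1-arylcycloalkenes (the (+)-α-pinene reagent gives (1S,2R)-trans-2-arylcycloalkanols, the same spatial sense as 2R,3S here), and buffered peroxide replaces B by OH with retention without cleaving the aryl esters; the closest known reaction types are the 1,4-reduction of benzopyrylium ions by dihydropyridines, the racemic hydroboration–oxidation of flav-2-enes to 2,3-trans-flavan-3-ols, and the Brown asymmetric hydroboration.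

**Step 7**
Reactants: 13 (2R,3S)-4'-O-benzyl-7,3'-bis-O-[3,4,5-tris(benzyloxy)benzoyl]catechin
Product: 14 (+)-catechin 7,3'-di-O-gallate
Conditions: H2 (1 atm), 20% Pd(OH)2/C, THF–MeOH (1:1), rt; filter, concentrate below 30 °C
Reagents that add atoms: none
Why: Catalytic hydrogenolysis removes all seven O-benzyl groups under neutral conditions that leave the aryl esters, the cyclic C2–O1 bond and both stereocentres untouched and give no base to drive 3'→4' acyl migration.

**Compound list**
1 | phloroglucinol | Oc1cc(O)cc(O)c1 | starting material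
2 | dimethyl[(2,4,6-trihydroxyphenyl)methylidene]ammonium chloride | C[N+](C)=Cc1c(O)cc(O)cc1O.[Cl-] | intermediate (not isolated)
3 | 2,4,6-trihydroxybenzaldehyde | O=Cc1c(O)cc(O)cc1O | intermediate
4 | 3,4,5-tris(benzyloxy)benzoic acid | O=C(O)c1cc(OCc2ccccc2)c(OCc2ccccc2)c(OCc2ccccc2)c1 | starting material
5 | 4-formyl-3,5-dihydroxyphenyl 3,4,5-tris(benzyloxy)benzoate | O=Cc1c(O)cc(OC(=O)c2cc(OCc3ccccc3)c(OCc3ccccc3)c(OCc3ccccc3)c2)cc1O | intermediate
6 | 3,4-dihydroxyacetophenone | CC(=O)c1ccc(O)c(O)c1 | starting material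
7 | 1-[4-(benzyloxy)-3-hydroxyphenyl]ethan-1-one | CC(=O)c1ccc(OCc2ccccc2)c(O)c1 | intermediate
8 | 5-acetyl-2-(benzyloxy)phenyl 3,4,5-tris(benzyloxy)benzoate | CC(=O)c1ccc(OCc2ccccc2)c(OC(=O)c2cc(OCc3ccccc3)c(OCc3ccccc3)c(OCc3ccccc3)c2)c1 | intermediate
9 | (E)-chalcone ArA–CH=CH–CO–ArB (ArA = 2,6-dihydroxy-4-galloyloxyphenyl, ArB = 4-benzyloxy-3-galloyloxyphenyl, galloyl = tri-O-benzylgalloyl) | O=C(/C=C/c1c(O)cc(OC(=O)c2cc(OCc3ccccc3)c(OCc3ccccc3)c(OCc3ccccc3)c2)cc1O)c1ccc(OCc2ccccc2)c(OC(=O)c2cc(OCc3ccccc3)c(OCc3ccccc3)c(OCc3ccccc3)c2)c1 | intermediate (not isolated)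
10 | 4'-benzyloxy-5-hydroxy-7,3'-bis[3,4,5-tris(benzyloxy)benzoyloxy]flavylium tetrafluoroborate | Oc1cc(OC(=O)c2cc(OCc3ccccc3)c(OCc3ccccc3)c(OCc3ccccc3)c2)cc2[o+]c(-c3ccc(OCc4ccccc4)c(OC(=O)c4cc(OCc5ccccc5)c(OCc5ccccc5)c(OCc5ccccc5)c4)c3)ccc12.F[B-](F)(F)F | intermediate
11 | the corresponding flav-2-ene (2-aryl-4H-chromene, C2=C3, C4H2) | Oc1cc(OC(=O)c2cc(OCc3ccccc3)c(OCc3ccccc3)c(OCc3ccccc3)c2)cc2OC(c3ccc(OCc4ccccc4)c(OC(=O)c4cc(OCc5ccccc5)c(OCc5ccccc5)c(OCc5ccccc5)c4)c3)=CCc12 | intermediate (not isolated)
12 | 2,3-trans-flavan-3-yl(isopinocampheyl)borane, same spatial arrangement as 13 (2S,3S by CIP because B ranks below C), phenol drawn free | C[C@H]1[C@H](B[C@H]3Cc4c(O)cc(OC(=O)c5cc(OCc6ccccc6)c(OCc6ccccc6)c(OCc6ccccc6)c5)cc4O[C@@H]3c7ccc(OCc8ccccc8)c(OC(=O)c8cc(OCc9ccccc9)c(OCc9ccccc9)c(OCc9ccccc9)c8)c7)C[C@@H]2C[C@H]1C2(C)C | intermediate (not isolated)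
13 | (2R,3S)-4'-O-benzyl-7,3'-bis-O-[3,4,5-tris(benzyloxy)benzoyl]catechin | O=C(Oc1cc(O)c2c(c1)O[C@H](c1ccc(OCc3ccccc3)c(OC(=O)c3cc(OCc4ccccc4)c(OCc4ccccc4)c(OCc4ccccc4)c3)c1)[C@@H](O)C2)c1cc(OCc2ccccc2)c(OCc2ccccc2)c(OCc2ccccc2)c1 | intermediate
14 | (2R,3S)-catechin 7,3'-di-O-gallate | O=C(Oc1cc(O)c2c(c1)O[C@H](c1ccc(O)c(OC(=O)c3cc(O)c(O)c(O)c3)c1)[C@@H](O)C2)c1cc(O)c(O)c(O)c1 | target

**Totals**
- Total step count: 7.
- Longest linear sequence: 5 steps (1→3→5→10→13→14). The branch 6→7→8→10→13→14 is equally long.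

**Three steps most likely to fail**

Step 6 is the riskiest step.
- Some hydride may add at C2, giving a racemic flav-3-ene that erodes the ee.
- The β-aryloxyborane may eliminate.
- The facial selectivity on this enol ether has never been tested.

The fallback sets out from 10 and comes back at 13. It moves the enantio-determining event from C–B to C–O bond formation.
- Open 10 with aq. NaOAc/MeCN to chalcone 9.
- Reduce 9 in 1,2 fashion (NaBH4, CeCl3·7H2O, MeOH–THF, −40 °C) to the racemic (E)-allylic alcohol F1.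
- Ionise it with a BINOL-derived N-triflylphosphoramide (5 mol %, toluene, −60 °C). Within the chiral ion pair, either of the two equivalent phenols closes onto the benzylic terminus to give the (2S)-flav-3-ene F2, which has the same spatial arrangement at C2 as 13.
- Hydroborate with BH3·SMe2 anti to the 2-aryl group (boron at C3, hydrogen at benzylic C4) and oxidise under the same buffered conditions to 13.

Step 2 is second.
- Only one of the two ortho-OH groups is chelated at any moment, so some 2-O-ester can form.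
- Diester can also form.

The fallback sets out from 3 and comes back at 5. It replaces selective mono-acylation by over-acylation followed by trimming.
- Acylate 3 with 2.1 equiv of 4 (DCC/DMAP). The reaction stops at the 2,4-bis-gallate F3 because the last OH is locked in the chelate.
- Remove only the ester ortho to CHO by hemiacetal-assisted methanolysis (MeOH, cat. imidazole, −10 °C). Methanol adds to the aldehyde, and the hemiacetal oxygen takes over the neighbouring acyl group through a six-membered transition state. The para ester has no such pathway, so 5 results.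

Step 5 is third.
- Long exposure to strong acid may attack the benzyl ethers or the activated 7-ester.
- The aldol step may be sluggish.

The fallback sets out from 8 and comes back at 9 and then 10. It forms the C3–C4 bond under neutral conditions.
- Brominate 8 with PhNMe3Br3 (THF, 0 °C) to the α-bromoketone F4.
- Treat with PPh3 (toluene) to get the phosphonium bromide F5.
- Liberate the stabilised phosphorane F6 with aq. Na2CO3.
- Carry out a Wittig olefination with 5 (toluene, 60 °C) to give isolated 9.
- A brief exposure to HBF4·OEt2 (CH2Cl2, 0 °C) then closes 9 to 10.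

**Further compounds**
F1 | step 6 | rac-(E)-1-(ArB)-3-(ArA)prop-2-en-1-ol (ArA and ArB as in 9) | OC(/C=C/c1c(O)cc(OC(=O)c2cc(OCc3ccccc3)c(OCc3ccccc3)c(OCc3ccccc3)c2)cc1O)c1ccc(OCc2ccccc2)c(OC(=O)c2cc(OCc3ccccc3)c(OCc3ccccc3)c(OCc3ccccc3)c2)c1
F2 | step 6 | (2S)-4'-benzyloxy-5-hydroxy-7,3'-bis[3,4,5-tris(benzyloxy)benzoyloxy]flav-3-ene | Oc1cc(OC(=O)c2cc(OCc3ccccc3)c(OCc3ccccc3)c(OCc3ccccc3)c2)cc2O[C@H](c3ccc(OCc4ccccc4)c(OC(=O)c4cc(OCc5ccccc5)c(OCc5ccccc5)c(OCc5ccccc5)c4)c3)C=Cc12
F3 | step 2 | 4-formyl-5-hydroxy-1,3-phenylene bis[3,4,5-tris(benzyloxy)benzoate] | O=Cc1c(O)cc(OC(=O)c2cc(OCc3ccccc3)c(OCc3ccccc3)c(OCc3ccccc3)c2)cc1OC(=O)c1cc(OCc2ccccc2)c(OCc2ccccc2)c(OCc2ccccc2)c1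
F4 | step 5 | 2-(benzyloxy)-5-(bromoacetyl)phenyl 3,4,5-tris(benzyloxy)benzoate | O=C(CBr)c1ccc(OCc2ccccc2)c(OC(=O)c2cc(OCc3ccccc3)c(OCc3ccccc3)c(OCc3ccccc3)c2)c1
F5 | step 5 | (2-aryl-2-oxoethyl)triphenylphosphonium bromide derived from F4 | O=C(C[P+](c1ccccc1)(c1ccccc1)c1ccccc1)c1ccc(OCc2ccccc2)c(OC(=O)c2cc(OCc3ccccc3)c(OCc3ccccc3)c(OCc3ccccc3)c2)c1.[Br-]
F6 | step 5 | aroylmethylenetriphenylphosphorane derived from F5 | O=C(C=P(c1ccccc1)(c1ccccc1)c1ccccc1)c1ccc(OCc2ccccc2)c(OC(=O)c2cc(OCc3ccccc3)c(OCc3ccccc3)c(OCc3ccccc3)c2)c1
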